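**Plan**
- The target is achiral, with no stereocentre and no stereogenic double bond, so only regiochemistry has to be controlled.
- Retrosynthesis: the three phenols are masked as MOM ethers. Ring C is then cut at O1–C8a and C4–C4a, giving a ring A aryne and the enol of a methyl 2-aryl-3-oxopropanoate that carries C2, C3, C4 and ring B.
- What allows this cut: ring A bears oxygen at C5, C7 and C8a, so an aryne across C4a–C8a has the C5 oxygen next to C4a. That oxygen polarises the triple bond, so the enolate oxygen adds at C8a and the carbanion left at C4a takes up the acyl carbon C4.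
- The 5'-prenyl group is traced back to an aromatic Claisen rearrangement of the 4'-O-(1,1-dimethylallyl) ether, and C2 to methyl formate.
- Forward: aryne precursor from phloroglucinol (steps 1–3), ring B enol from homovanillic acid (steps 4–9), union with closure of ring C (step 10), removal of the MOM groups (step 11).

Key step: step 10

Remark: enol 16 is drawn as the hydrogen-bonded Z-enol, the tautomer expected to dominate for 2-aryl-3-oxopropanoates; it equilibrates with the aldehyde form, and both give the same enolate.

**Route**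

Step 1
Reactants: 1 phloroglucinol
Product: 3 3,5-bis(methoxymethoxy)phenol, via mono-MOM ether 2 (not isolated)
Conditions: MOMCl (2.0 equiv), i-Pr2NEt (2.2 equiv), DMF, 0 °C → rt; chromatography
Reagents that add atoms: chloromethyl methyl ether, COCCl
Why: Base-mediated O-alkylation (MOM protection) of three equivalent hydroxyls is statistical, so two equivalents of MOMCl should give the bis-ether as the main fraction, which differs enough in polarity from the other ethers to be separated.

Step 2
Reactants: 3 3,5-bis(methoxymethoxy)phenol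
Product: 4 2-bromo-3,5-bis(methoxymethoxy)phenol
Conditions: NBS (1.0 equiv), CH2Cl2, −78 °C → −40 °C
Reagents that add atoms: N-bromosuccinimide, O=C1CCC(=O)N1Br
Why: Electrophilic aromatic bromination of a phenol with NBS in a non-polar solvent is steered ortho by hydrogen bonding of the hydroxyl to the reagent, and C2 is further activated as ortho to one MOM-oxy group and para to the other.

Step 3
Reactants: 4 2-bromo-3,5-bis(methoxymethoxy)phenol
Product: 8 3,5-bis(methoxymethoxy)-2-(trimethylsilyl)phenyl trifluoromethanesulfonate, via aryl trimethylsilyl ether 5 (not isolated), via ortho-lithiated silyl ether 6 (not isolated), via lithium 2-silylphenoxide 7 (not isolated)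
Conditions: HMDS, THF, 70 °C, then evaporation; n-BuLi, THF, −100 °C; Tf2O, −100 → −78 °C
Reagents that add atoms: hexamethyldisilazane, C[Si](C)(C)N[Si](C)(C)C; trifluoromethanesulfonic anhydride, O=S(=O)(OS(=O)(=O)C(F)(F)F)C(F)(F)F
Why: O-silylation, bromine–lithium exchange, anionic 1,3 O→C silyl shift (retro-Brook rearrangement) and triflation of the phenoxide form the standard one-flask passage from ortho-bromophenols to ortho-silylaryl triflates, and the exchange at −100 °C should outrun any MOM-directed deprotonation.

Step 4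
Reactants: 9 homovanillic acid
Product: 10 methyl homovanillate (methyl 2-(4-hydroxy-3-methoxyphenyl)acetate)
Conditions: MeOH, H2SO4 (cat.), reflux
Reagents that add atoms: methanol, CO
Why: Fischer esterification of the aliphatic acid in excess methanol should proceed cleanly and leaves the phenol untouched.

Step 5
Reactants: 10 methyl homovanillate
Product: 11 methyl 2-[3-methoxy-4-(2-methylbut-3-yn-2-yloxy)phenyl]acetate
Conditions: 3-chloro-3-methylbut-1-yne (1.5 equiv), DBU, CuCl2 (cat.), MeCN, 0 °C → rt
Reagents that add atoms: 3-chloro-3-methylbut-1-yne, CC(C)(Cl)C#C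
Why: Copper-catalysed propargylic substitution of a tertiary propargyl chloride by a phenoxide is the usual way to aryl 1,1-dimethylpropargyl ethers, and DBU at 0 °C should leave the methyl ester alone.

Step 6
Reactants: 11 methyl 2-[3-methoxy-4-(2-methylbut-3-yn-2-yloxy)phenyl]acetate
Product: 12 methyl 2-[3-methoxy-4-(2-methylbut-3-en-2-yloxy)phenyl]acetate
Conditions: H2 (1 atm), Pd/CaCO3 poisoned with Pb(OAc)2 (Lindlar catalyst), quinoline, EtOAc, rt
Reagents that add atoms: none
Why: Lindlar semi-hydrogenation should stop the terminal alkyne at the alkene, the poisoned surface being too inactive to reduce further or to hydrogenolyse the tertiary allylic ether.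

Step 7
Reactants: 12 methyl 2-[3-methoxy-4-(2-methylbut-3-en-2-yloxy)phenyl]acetate
Product: 13 methyl 2-[4-hydroxy-3-methoxy-5-(3-methylbut-2-en-1-yl)phenyl]acetate
Conditions: xylenes (degassed), 130 °C
Reagents that add atoms: none
Why: In this aromatic Claisen rearrangement the [3,3] shift delivers the terminal CH2 of the 1,1-dimethylallyl group to C5, the only ortho position that can re-aromatise (C3 carries the methoxy group and the para position is blocked), which turns the reverse-prenyl ether into the C-prenyl phenol.

Step 8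
Reactants: 13 methyl 2-[4-hydroxy-3-methoxy-5-(3-methylbut-2-en-1-yl)phenyl]acetate
Product: 14 methyl 2-[3-methoxy-4-(methoxymethoxy)-5-(3-methylbut-2-en-1-yl)phenyl]acetate
Conditions: MOMCl (1.5 equiv), i-Pr2NEt (2 equiv), CH2Cl2, 0 → 40 °C
Reagents that add atoms: chloromethyl methyl ether, COCCl
Why: MOM protection of the flanked phenol under amine base is routine and is needed because a free phenoxide would itself add to the aryne in step 10.

Step 9
Reactants: 14 methyl 2-[3-methoxy-4-(methoxymethoxy)-5-(3-methylbut-2-en-1-yl)phenyl]acetate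
Product: 16 methyl (Z)-3-hydroxy-2-[3-methoxy-4-(methoxymethoxy)-5-(3-methylbut-2-en-1-yl)phenyl]prop-2-enoate, via sodium enolate 15 (not isolated)
Conditions: NaH (2.5 equiv), HCO2Me (10 equiv), THF, 0 °C → rt; then AcOH, 0 °C
Reagents that add atoms: methyl formate, COC=O
Why: Crossed Claisen condensation (C-formylation) of an arylacetate with non-enolisable methyl formate is driven by formation of the stabilised sodium enolate, and buffered acidification should give the enol without loss of the MOM ether.

Step 10
Reactants: 8 3,5-bis(methoxymethoxy)-2-(trimethylsilyl)phenyl trifluoromethanesulfonate; 16 methyl (Z)-3-hydroxy-2-[3-methoxy-4-(methoxymethoxy)-5-(3-methylbut-2-en-1-yl)phenyl]prop-2-enoate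
Product: 20 5,7,4'-tris-O-(methoxymethyl)-2'-deoxypiscerythrone, via caesium enolate 17 (not isolated), via 3,5-bis(methoxymethoxy)benzyne 18 (not isolated), via aryl caesium adduct 19 (not isolated)
Conditions: CsF (4 equiv), THF, 65 °C; 8 (1.3 equiv) added over 6 h
Reagents that add atoms: none
Why: Proposed new method: CsF converts enol 16 into caesium enolate 17 and, by attack on silicon with loss of triflate, releases aryne 18; the enolate oxygen adds to C8a, the aryne carbon remote from the C5 MOM-oxy group, which forms O1–C8a and leaves the carbanion of 19 at C4a, where the adjacent C–O bond stabilises it inductively, and this carbanion attacks the cis ester carbonyl and expels methoxide to form C4–C4a. The closest known reaction type is the CsF-mediated annulation of ortho-silylaryl triflates with methyl salicylates to xanthones, in which a phenoxide stands where the enolate of a formyl arylacetate stands here; insertion of arynes into the C–C bond of β-keto esters is the competing C-attack manifold of such enolates. Ring C closes by a 6-exo-trig acyl substitution of the aryl anion on the ester carbonyl. No stereocentre is created. The step needs two selectivities: the sense of addition to the aryne, secured by the C5 oxygen, which distorts the triple bond so that the nucleophile enters at the distal carbon, and O- rather than C-arylation, favoured because the enolate carbon is fully substituted by aryl, ester and formyl carbon while the formyl oxygen is the exposed, hard terminus of a loosely paired caesium enolate. The Z (U-shaped) enolate places the ester cis to the new aryl ether as ring closure demands, and slow release of the aryne in THF at 65 °C should keep protonation of 19 behind cyclisation.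

Step 11
Reactants: 20 5,7,4'-tris-O-(methoxymethyl)-2'-deoxypiscerythrone
Product: 21 2'-deoxypiscerythrone
Conditions: HCl (0.5 M in MeOH), 40 °C, stopped at full conversion
Reagents that add atoms: none
Why: Acid-catalysed acetal exchange with methanol should cleave the three aryl MOM ethers, while at this acidity and temperature protonation of the trisubstituted prenyl alkene should be too slow to close a chroman.

**Compound list**

1 | phloroglucinol (benzene-1,3,5-triol) | Oc1cc(O)cc(O)c1 | starting material
2 | 5-(methoxymethoxy)benzene-1,3-diol | COCOc1cc(O)cc(O)c1 | intermediate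
3 | 3,5-bis(methoxymethoxy)phenol | COCOc1cc(O)cc(OCOC)c1 | intermediate
4 | 2-bromo-3,5-bis(methoxymethoxy)phenol | COCOc1cc(O)c(Br)c(OCOC)c1 | intermediate
5 | [2-bromo-3,5-bis(methoxymethoxy)phenoxy]trimethylsilane | COCOc1cc(O[Si](C)(C)C)c(Br)c(OCOC)c1 | intermediate
6 | [2,4-bis(methoxymethoxy)-6-(trimethylsilyloxy)phenyl]lithium | COCOc1cc(O[Si](C)(C)C)c([Li])c(OCOC)c1 | intermediate
7 | lithium 3,5-bis(methoxymethoxy)-2-(trimethylsilyl)phenoxide | COCOc1cc([O-])c([Si](C)(C)C)c(OCOC)c1.[Li+] | intermediate
8 | 3,5-bis(methoxymethoxy)-2-(trimethylsilyl)phenyl trifluoromethanesulfonate | COCOc1cc(OCOC)c([Si](C)(C)C)c(OS(=O)(=O)C(F)(F)F)c1 | intermediate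
9 | homovanillic acid (2-(4-hydroxy-3-methoxyphenyl)acetic acid) | COc1cc(CC(=O)O)ccc1O | starting material
10 | methyl homovanillate (methyl 2-(4-hydroxy-3-methoxyphenyl)acetate) | COC(=O)Cc1ccc(O)c(OC)c1 | intermediate
11 | methyl 2-[3-methoxy-4-(2-methylbut-3-yn-2-yloxy)phenyl]acetate | COC(=O)Cc1ccc(OC(C)(C)C#C)c(OC)c1 | intermediate
12 | methyl 2-[3-methoxy-4-(2-methylbut-3-en-2-yloxy)phenyl]acetate | COC(=O)Cc1ccc(OC(C)(C)C=C)c(OC)c1 | intermediate
13 | methyl 2-[4-hydroxy-3-methoxy-5-(3-methylbut-2-en-1-yl)phenyl]acetate | COC(=O)Cc1cc(OC)c(O)c(CC=C(C)C)c1 | intermediate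
14 | methyl 2-[3-methoxy-4-(methoxymethoxy)-5-(3-methylbut-2-en-1-yl)phenyl]acetate | COC(=O)Cc1cc(OC)c(OCOC)c(CC=C(C)C)c1 | intermediate
15 | sodium (Z)-3-methoxy-2-[3-methoxy-4-(methoxymethoxy)-5-(3-methylbut-2-en-1-yl)phenyl]-3-oxoprop-1-en-1-olate | COC(=O)/C(=C\[O-])c1cc(OC)c(OCOC)c(CC=C(C)C)c1.[Na+] | intermediate
16 | methyl (Z)-3-hydroxy-2-[3-methoxy-4-(methoxymethoxy)-5-(3-methylbut-2-en-1-yl)phenyl]prop-2-enoate | COC(=O)/C(=C\O)c1cc(OC)c(OCOC)c(CC=C(C)C)c1 | intermediate
17 | caesium (Z)-3-methoxy-2-[3-methoxy-4-(methoxymethoxy)-5-(3-methylbut-2-en-1-yl)phenyl]-3-oxoprop-1-en-1-olate | COC(=O)/C(=C\[O-])c1cc(OC)c(OCOC)c(CC=C(C)C)c1.[Cs+] | intermediate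
18 | 3,5-bis(methoxymethoxy)benzyne (1,2-didehydro-3,5-bis(methoxymethoxy)benzene) | COCOC1=CC(OCOC)=CC#C1 | intermediate
19 | caesium 2-{[(Z)-3-methoxy-2-[3-methoxy-4-(methoxymethoxy)-5-(3-methylbut-2-en-1-yl)phenyl]-3-oxoprop-1-en-1-yl]oxy}-4,6-bis(methoxymethoxy)benzen-1-ide | COC(=O)/C(=C\Oc1cc(OCOC)cc(OCOC)[c-]1)c1cc(OC)c(OCOC)c(CC=C(C)C)c1.[Cs+] | intermediate
20 | 5,7,4'-tris-O-(methoxymethyl)-2'-deoxypiscerythrone (3-[3-methoxy-4-(methoxymethoxy)-5-(3-methylbut-2-en-1-yl)phenyl]-5,7-bis(methoxymethoxy)-4H-chromen-4-one) | COCOc1cc(OCOC)c2c(=O)c(-c3cc(OC)c(OCOC)c(CC=C(C)C)c3)coc2c1 | intermediate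
21 | 2'-deoxypiscerythrone (5,7-dihydroxy-3-[4-hydroxy-3-methoxy-5-(3-methylbut-2-en-1-yl)phenyl]-4H-chromen-4-one) | COc1cc(-c2coc3cc(O)cc(O)c3c2=O)cc(CC=C(C)C)c1O | target

**Count**

Total steps: 11 (3 for the aryne precursor, 6 for the ring B enol, 2 after the union).
Longest linear sequence: 8 steps (9 → 21, steps 4–11).

**Steps most likely to fail**

Step 10. The ambident enolate may arylate at carbon, which leads on to insertion of the aryne into the C–CHO bond. Alternatively, the aryl anion of 19 may be protonated before it reaches the ester, so that ring C is not closed. The fallback is the known deoxybenzoin route to isoflavones; it sets out from 1 and 14 and rejoins the route at 21.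
- 1 is exhaustively alkylated (MOMCl, NaH, DMF) to 1,3,5-tris(methoxymethoxy)benzene F1.
- Ester 14 is converted with MeNH(OMe)·HCl and i-PrMgCl (THF, −20 °C) into the Weinreb amide N-methoxy-N-methyl-2-[3-methoxy-4-(methoxymethoxy)-5-(3-methylbut-2-en-1-yl)phenyl]acetamide F2.
- F1 is lithiated between two MOM-oxy groups (n-BuLi, THF, 0 °C) and acylated by F2 at −78 °C to the deoxybenzoin 2-[3-methoxy-4-(methoxymethoxy)-5-(3-methylbut-2-en-1-yl)phenyl]-1-[2,4,6-tris(methoxymethoxy)phenyl]ethan-1-one F3.
- Condensation with N,N-dimethylformamide dimethyl acetal (toluene, 100 °C) adds C2 as the enaminone (E)-3-(dimethylamino)-2-[3-methoxy-4-(methoxymethoxy)-5-(3-methylbut-2-en-1-yl)phenyl]-1-[2,4,6-tris(methoxymethoxy)phenyl]prop-2-en-1-one F4.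
- Methanolic HCl at 40 °C should then remove the four MOM groups, and the freed ortho-hydroxyl closes ring C by conjugate addition and loss of dimethylamine, which gives 21.

Step 2. Bromination may occur para to the hydroxyl, at the carbon between the two MOM ethers, or twice; either outcome gives material that cannot undergo the silyl shift of step 3. The fallback replaces electrophilic halogenation by directed ortho-metalation; it sets out from 3 and rejoins the route at 8.
- 3 is treated with isopropyl isocyanate and Et3N (CH2Cl2, rt) to give 3,5-bis(methoxymethoxy)phenyl N-(propan-2-yl)carbamate F5.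
- After transient N-silylation (TBSOTf, TMEDA, Et2O), n-BuLi/TMEDA at −78 °C should remove the proton between the carbamate and the neighbouring MOM ether, the carbamate being the stronger director. TMSCl and aqueous work-up then give 3,5-bis(methoxymethoxy)-2-(trimethylsilyl)phenyl N-(propan-2-yl)carbamate F6.
- Et2NH and DBU in MeCN at 40 °C cleave the carbamate, and PhNTf2 added to the same flask triflates the phenoxide to give 8.

Step 11. Once the 4'-hydroxyl is free, acid may add it to the prenyl double bond and close a 2,2-dimethylchroman, or methanol may add across that alkene while the last MOM group is still being removed. The fallback carries the ring B phenol as an allyl ether, so that acid never meets the free ortho-prenyl phenol; it sets out from 13 and rejoins the route at 21.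
- 13 is alkylated with allyl bromide and K2CO3 in acetone to methyl 2-[3-methoxy-5-(3-methylbut-2-en-1-yl)-4-(prop-2-en-1-yloxy)phenyl]acetate F7.
- Formylation as in step 9 gives methyl (Z)-3-hydroxy-2-[3-methoxy-5-(3-methylbut-2-en-1-yl)-4-(prop-2-en-1-yloxy)phenyl]prop-2-enoate F8.
- Annulation with 8 under the conditions of step 10 gives 4'-O-allyl-5,7-bis-O-(methoxymethyl)-2'-deoxypiscerythrone F9.
- Methanolic HCl removes the two ring A MOM groups to give 4'-O-allyl-2'-deoxypiscerythrone F10.
- Pd(PPh3)4 (zerovalent palladium, cat.) with morpholine in THF at rt transfers the allyl group to the amine and should release 21 under neutral conditions.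

Further compounds
F1 | step 10 | 1,3,5-tris(methoxymethoxy)benzene | COCOc1cc(OCOC)cc(OCOC)c1
F2 | step 10 | N-methoxy-N-methyl-2-[3-methoxy-4-(methoxymethoxy)-5-(3-methylbut-2-en-1-yl)phenyl]acetamide | CON(C)C(=O)Cc1cc(OC)c(OCOC)c(CC=C(C)C)c1
F3 | step 10 | 2-[3-methoxy-4-(methoxymethoxy)-5-(3-methylbut-2-en-1-yl)phenyl]-1-[2,4,6-tris(methoxymethoxy)phenyl]ethan-1-one | COCOc1cc(OCOC)c(C(=O)Cc2cc(OC)c(OCOC)c(CC=C(C)C)c2)c(OCOC)c1
F4 | step 10 | (E)-3-(dimethylamino)-2-[3-methoxy-4-(methoxymethoxy)-5-(3-methylbut-2-en-1-yl)phenyl]-1-[2,4,6-tris(methoxymethoxy)phenyl]prop-2-en-1-one | CN(C)/C=C(/C(=O)c1c(OCOC)cc(OCOC)cc1OCOC)c1cc(OC)c(OCOC)c(CC=C(C)C)c1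
F5 | step 2 | 3,5-bis(methoxymethoxy)phenyl N-(propan-2-yl)carbamate | CC(C)NC(=O)Oc1cc(OCOC)cc(OCOC)c1
F6 | step 2 | 3,5-bis(methoxymethoxy)-2-(trimethylsilyl)phenyl N-(propan-2-yl)carbamate | CC(C)NC(=O)Oc1cc(OCOC)cc(OCOC)c1[Si](C)(C)C
F7 | step 11 | methyl 2-[3-methoxy-5-(3-methylbut-2-en-1-yl)-4-(prop-2-en-1-yloxy)phenyl]acetate | COC(=O)Cc1cc(OC)c(OCC=C)c(CC=C(C)C)c1
F8 | step 11 | methyl (Z)-3-hydroxy-2-[3-methoxy-5-(3-methylbut-2-en-1-yl)-4-(prop-2-en-1-yloxy)phenyl]prop-2-enoate | COC(=O)/C(=C\O)c1cc(OC)c(OCC=C)c(CC=C(C)C)c1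
F9 | step 11 | 4'-O-allyl-5,7-bis-O-(methoxymethyl)-2'-deoxypiscerythrone | COCOc1cc(OCOC)c2c(=O)c(-c3cc(OC)c(OCC=C)c(CC=C(C)C)c3)coc2c1
F10 | step 11 | 4'-O-allyl-2'-deoxypiscerythrone | COc1cc(-c2coc3cc(O)cc(O)c3c2=O)cc(CC=C(C)C)c1OCC=C
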